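**Retrosynthetic overview**

- The target is 7-O-prenyl-limocitrin. Its flavonol ring C is the enol of a 2-arylchroman-3,4-dione, so C3 and C4 are both carbonyl-level carbons and the C3–C4 bond is cut as a polarity-reversed (benzoin) union of two aldehydes.
- Dialdehyde 11 is assembled through the O1–C2 ether from ring A salicylaldehyde 4 and α-bromo ester 8 (ring B, from homovanillic acid), then reduction and re-oxidation.
- Rings A and B are bought as arenes; the C8 methoxy group is put on ring A by iodination and copper-catalysed methoxylation. Ring C is the only ring formed (step 9) and is aromatised last (step 12).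
- After debenzylation, the prenyl group is placed at the flavanonol stage, where 7-OH is the one acidic, unchelated phenol conjugated to C4=O.

Key step: step 9

Remark on the chemistry: the target has no stereocentre; 8–11 and all chroman-4-ones are racemic, and 12, 13 and 15 are drawn as the (2R,3R) enantiomer of the trans pair, any cis isomer converging in step 12.

**Step 1**
Reactants: 1 3,5-bis(benzyloxy)phenol
Product: 2 2,4-bis(benzyloxy)-6-hydroxybenzaldehyde
Conditions: MgCl2, Et3N, (CH2O)n, MeCN, reflux; aq. HCl work-up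
Reagents that add atoms: paraformaldehyde (formaldehyde), C=O
Why: Casnati–Skattebøl ortho-formylation, in which the magnesium phenoxide delivers formaldehyde to one of the two equivalent ortho carbons and a second formaldehyde oxidises the hydroxymethyl group by hydride transfer.

**Step 2**
Reactants: 2 2,4-bis(benzyloxy)-6-hydroxybenzaldehyde
Product: 3 4,6-bis(benzyloxy)-2-hydroxy-3-iodobenzaldehyde
Conditions: N-iodosuccinimide, CF3CO2H (cat.), MeCN, 0 °C to rt
Reagents that add atoms: N-iodosuccinimide, O=C1CCC(=O)N1I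
Why: Electrophilic aromatic iodination, directed by the free phenol to its only open ortho carbon (C3), which is also para to the 6-benzyloxy group and less hindered than C5 between two benzyloxy groups.

**Step 3**
Reactants: 3 4,6-bis(benzyloxy)-2-hydroxy-3-iodobenzaldehyde
Product: 4 4,6-bis(benzyloxy)-2-hydroxy-3-methoxybenzaldehyde
Conditions: NaOMe, CuBr (cat.), MeOH–DMF, 100 °C; then aq. HCl
Reagents that add atoms: sodium methoxide, C[O-].[Na+]
Why: Ullmann-type copper-catalysed methoxylation of an ortho-iodophenoxide, the reaction type that turns 5-halovanillins into syringaldehyde, tolerated by the non-enolisable aldehyde and the benzyl ethers.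

**Step 4**
Reactants: 5 homovanillic acid
Product: 6 benzyl 2-[4-(benzyloxy)-3-methoxyphenyl]acetate
Conditions: BnBr, K2CO3, DMF, rt to 50 °C
Reagents that add atoms: benzyl bromide, BrCc1ccccc1
Why: Williamson-type O-alkylation in which carboxylate and phenoxide are both benzylated in one operation.

**Step 5**
Reactants: 6 benzyl 2-[4-(benzyloxy)-3-methoxyphenyl]acetate
Product: 8 benzyl 2-bromo-2-[4-(benzyloxy)-3-methoxyphenyl]acetate (racemic), via silyl ketene acetal 7 (not isolated)
Conditions: LiN(SiMe3)2, Me3SiCl, THF, −78 °C; then N-bromosuccinimide, −78 to 0 °C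
Reagents that add atoms: N-bromosuccinimide, O=C1CCC(=O)N1Br; chlorotrimethylsilane, C[Si](C)(C)Cl (silicon stays only in 7)
Why: α-Bromination of an ester through its silyl ketene acetal, which avoids radical conditions that would attack the benzylic ether positions and forms the new stereocentre as a racemate.

**Step 6**
Reactants: 4 4,6-bis(benzyloxy)-2-hydroxy-3-methoxybenzaldehyde; 8 benzyl 2-bromo-2-[4-(benzyloxy)-3-methoxyphenyl]acetate
Product: 9 benzyl 2-[3,5-bis(benzyloxy)-2-formyl-6-methoxyphenoxy]-2-[4-(benzyloxy)-3-methoxyphenyl]acetate (racemic)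
Conditions: K2CO3, DMF, rt
Reagents that add atoms: none
Why: Williamson ether synthesis, the phenoxide displacing the activated secondary benzylic α-bromo ester to form the O1–C2 ether (racemic at C2) under a carbonate base that leaves the aldehyde alone.

**Step 7**
Reactants: 9 benzyl 2-[3,5-bis(benzyloxy)-2-formyl-6-methoxyphenoxy]-2-[4-(benzyloxy)-3-methoxyphenyl]acetate
Product: 10 2-[3,5-bis(benzyloxy)-2-(hydroxymethyl)-6-methoxyphenoxy]-2-[4-(benzyloxy)-3-methoxyphenyl]ethan-1-ol (racemic)
Conditions: LiAlH4, THF, 0 °C; aq. potassium sodium tartrate work-up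
Reagents that add atoms: none
Why: Hydride reduction of ester and aryl aldehyde to the diol, which brings both carbons to one oxidation level for a single mild oxidation.

**Step 8**
Reactants: 10 2-[3,5-bis(benzyloxy)-2-(hydroxymethyl)-6-methoxyphenoxy]-2-[4-(benzyloxy)-3-methoxyphenyl]ethan-1-ol
Product: 11 2-[3,5-bis(benzyloxy)-2-formyl-6-methoxyphenoxy]-2-[4-(benzyloxy)-3-methoxyphenyl]acetaldehyde (racemic)
Conditions: Dess–Martin periodinane, NaHCO3, CH2Cl2, 0 °C to rt; used without delay
Reagents that add atoms: none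
Why: Dess–Martin oxidation of the primary and the benzylic alcohol under buffered, non-basic conditions that suit the enolisable α-aryloxy aldehyde.

**Step 9**
Reactants: 11 2-[3,5-bis(benzyloxy)-2-formyl-6-methoxyphenoxy]-2-[4-(benzyloxy)-3-methoxyphenyl]acetaldehyde
Product: 12 trans-5,7-bis(benzyloxy)-2-[4-(benzyloxy)-3-methoxyphenyl]-3-hydroxy-8-methoxychroman-4-one (racemic)
Conditions: 2-(pentafluorophenyl)-6,7-dihydro-5H-pyrrolo[2,1-c][1,2,4]triazol-2-ium tetrafluoroborate (20 mol %), Et3N (20 mol %), toluene, rt, argon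
Reagents that add atoms: none
Why: Proposed new method: the triazolylidene adds to the ring A aldehyde, the benzylic C–H of the adduct is lost to give the Breslow intermediate (acyl anion equivalent at C4), this attacks the side-chain aldehyde to form C3–C4, and collapse to the C4 ketone releases the carbene; the closest known reaction type is the carbene-catalysed intramolecular crossed benzoin of 2-(2-oxoalkoxy)benzaldehydes to 3-hydroxychroman-4-ones, extended here from a ketone acceptor to an enolisable α-aryloxy aldehyde. Ring C closes in the 6-exo-trig mode through the O1–C2 ether tether. C3 is the new stereocentre and is set relative to the existing racemic C2 by a chair-like transition state with the C2 aryl group equatorial, backed by amine-mediated epimerisation α to the new ketone toward the diequatorial trans isomer; C2 itself is not touched. The step needs intramolecular over intermolecular coupling, which the tether secures, and it needs C4 rather than C3 as donor, because a Breslow intermediate at C3 could expel the ring A phenoxide (internal redox to an aryl ester) instead of cyclising. The more acidic benzylic C–H of the ring A adduct and the α-branching of the side-chain aldehyde favour the C4 donor, and a small, electron-poor N-pentafluorophenyl carbene that adds reversibly, with a weak amine base in catalytic amount only, is chosen to support this and to limit enolisation of 11. Should C3 act as donor and still cyclise, the isomeric 4-hydroxychroman-3-one shares the enediol with 12 and should tautomerise to it, and neither the configuration nor any cis isomer matters because step 12 removes both stereocentres.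

**Step 10**
Reactants: 12 trans-5,7-bis(benzyloxy)-2-[4-(benzyloxy)-3-methoxyphenyl]-3-hydroxy-8-methoxychroman-4-one
Product: 13 trans-3,5,7-trihydroxy-2-(4-hydroxy-3-methoxyphenyl)-8-methoxychroman-4-one (racemic)
Conditions: H2 (1 atm), Pd/C (10 wt %), EtOAc–MeOH, rt
Reagents that add atoms: none
Why: Hydrogenolysis of the three benzyl aryl ethers over palladium at ambient pressure, mild enough to leave the chromanone carbonyl, the C2–O1 bond and both stereocentres of the flavanonol untouched.

**Step 11**
Reactants: 13 trans-3,5,7-trihydroxy-2-(4-hydroxy-3-methoxyphenyl)-8-methoxychroman-4-one; 14 prenyl bromide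
Product: 15 trans-3,5-dihydroxy-2-(4-hydroxy-3-methoxyphenyl)-8-methoxy-7-[(3-methylbut-2-en-1-yl)oxy]chroman-4-one (racemic)
Conditions: K2CO3 (1.05 equiv), DMF, 0 °C to rt, argon
Reagents that add atoms: none
Why: Williamson alkylation under acidity control, since 7-OH (para to the C4 carbonyl) is the most acidic hydroxyl while 5-OH is chelated to C4=O, 4'-OH is an unconjugated guaiacol and 3-OH is an alcohol, so one equivalent of carbonate should direct the prenyl group to O7 as in 7-O-alkylation of 5,7,4'-trihydroxyflavanones.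

**Step 12**
Reactants: 15 trans-3,5-dihydroxy-2-(4-hydroxy-3-methoxyphenyl)-8-methoxy-7-[(3-methylbut-2-en-1-yl)oxy]chroman-4-one
Product: 16 3,5-dihydroxy-2-(4-hydroxy-3-methoxyphenyl)-8-methoxy-7-[(3-methylbut-2-en-1-yl)oxy]-4H-chromen-4-one (target)
Conditions: H2O2 (30 % aq.), NaOH (aq.), MeOH, 0 °C to rt; then aq. HCl
Reagents that add atoms: none
Why: Dehydrogenation of the flavanonol through its enediolate with alkaline H2O2, the closing stage of the Algar–Flynn–Oyamada reaction, which spares the electron-rich prenyl alkene and removes both stereocentres.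

**Compound list**

1 | 3,5-bis(benzyloxy)phenol | Oc1cc(OCc2ccccc2)cc(OCc2ccccc2)c1 | starting material
2 | 2,4-bis(benzyloxy)-6-hydroxybenzaldehyde | O=Cc1c(O)cc(OCc2ccccc2)cc1OCc1ccccc1 | intermediate
3 | 4,6-bis(benzyloxy)-2-hydroxy-3-iodobenzaldehyde | O=Cc1c(O)c(I)c(OCc2ccccc2)cc1OCc1ccccc1 | intermediate
4 | 4,6-bis(benzyloxy)-2-hydroxy-3-methoxybenzaldehyde | O=Cc1c(O)c(OC)c(OCc2ccccc2)cc1OCc1ccccc1 | intermediate
5 | homovanillic acid | COc1cc(CC(=O)O)ccc1O | starting material
6 | benzyl 2-[4-(benzyloxy)-3-methoxyphenyl]acetate | COc1cc(CC(=O)OCc2ccccc2)ccc1OCc1ccccc1 | intermediate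
7 | {1-(benzyloxy)-2-[4-(benzyloxy)-3-methoxyphenyl]ethenyl}oxy(trimethyl)silane (silyl ketene acetal, E/Z mixture, not isolated) | COc1cc(C=C(OCc2ccccc2)O[Si](C)(C)C)ccc1OCc1ccccc1 | intermediate
8 | benzyl 2-bromo-2-[4-(benzyloxy)-3-methoxyphenyl]acetate (racemic) | COc1cc(C(Br)C(=O)OCc2ccccc2)ccc1OCc1ccccc1 | intermediate
9 | benzyl 2-[3,5-bis(benzyloxy)-2-formyl-6-methoxyphenoxy]-2-[4-(benzyloxy)-3-methoxyphenyl]acetate (racemic) | O=C(OCc1ccccc1)C(Oc1c(C=O)c(OCc2ccccc2)cc(OCc2ccccc2)c1OC)c1ccc(OCc2ccccc2)c(OC)c1 | intermediate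
10 | 2-[3,5-bis(benzyloxy)-2-(hydroxymethyl)-6-methoxyphenoxy]-2-[4-(benzyloxy)-3-methoxyphenyl]ethan-1-ol (racemic) | OCC(Oc1c(CO)c(OCc2ccccc2)cc(OCc2ccccc2)c1OC)c1ccc(OCc2ccccc2)c(OC)c1 | intermediate
11 | 2-[3,5-bis(benzyloxy)-2-formyl-6-methoxyphenoxy]-2-[4-(benzyloxy)-3-methoxyphenyl]acetaldehyde (racemic) | O=CC(Oc1c(C=O)c(OCc2ccccc2)cc(OCc2ccccc2)c1OC)c1ccc(OCc2ccccc2)c(OC)c1 | intermediate
12 | trans-5,7-bis(benzyloxy)-2-[4-(benzyloxy)-3-methoxyphenyl]-3-hydroxy-8-methoxychroman-4-one (racemic, 2R,3R drawn) | COc1cc([C@H]2Oc3c(OC)c(OCc4ccccc4)cc(OCc4ccccc4)c3C(=O)[C@@H]2O)ccc1OCc1ccccc1 | intermediate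
13 | trans-3,5,7-trihydroxy-2-(4-hydroxy-3-methoxyphenyl)-8-methoxychroman-4-one (racemic, 2R,3R drawn) | COc1cc([C@H]2Oc3c(OC)c(O)cc(O)c3C(=O)[C@@H]2O)ccc1O | intermediate
14 | prenyl bromide (1-bromo-3-methylbut-2-ene) | CC(C)=CCBr | starting material
15 | trans-3,5-dihydroxy-2-(4-hydroxy-3-methoxyphenyl)-8-methoxy-7-[(3-methylbut-2-en-1-yl)oxy]chroman-4-one (racemic, 2R,3R drawn) | COc1cc([C@H]2Oc3c(OC)c(OCC=C(C)C)cc(O)c3C(=O)[C@@H]2O)ccc1O | intermediate
16 | 3,5-dihydroxy-2-(4-hydroxy-3-methoxyphenyl)-8-methoxy-7-[(3-methylbut-2-en-1-yl)oxy]-4H-chromen-4-one (CNP0210396.0) | COc1cc(-c2oc3c(OC)c(OCC=C(C)C)cc(O)c3c(=O)c2O)ccc1O | target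

**Step count and risks**

Total step count: 12. Longest linear sequence: 10 steps (steps 1, 2, 3, 6, 7, 8, 9, 10, 11, 12, from 1 to 16).

Steps most likely to fail:

1. Step 9 (Proposed new method). The carbene may engage the side-chain aldehyde first, and the resulting Breslow intermediate may expel the ring A phenoxide, which cuts the tether by internal redox. Amine-induced enolisation of the α-aryloxy aldehyde may also lead to aldol closure onto the aryl aldehyde to a five-membered ring, or the doubly ortho-substituted aryl aldehyde may be too slow a donor. The fallback uses known chemistry and closes ring C at O1–C2 instead; it sets out from 4 and returns at 12.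
   - Protection of 4 (MOMCl, NaH, DMF) should give 4,6-bis(benzyloxy)-3-methoxy-2-(methoxymethoxy)benzaldehyde F1.
   - Addition of MeMgBr in THF should give 1-[4,6-bis(benzyloxy)-3-methoxy-2-(methoxymethoxy)phenyl]ethan-1-ol F2.
   - Dess–Martin oxidation should give 1-[4,6-bis(benzyloxy)-3-methoxy-2-(methoxymethoxy)phenyl]ethan-1-one F3.
   - Claisen–Schmidt condensation with 4-(benzyloxy)-3-methoxybenzaldehyde (KOH, EtOH) should give (E)-1-[4,6-bis(benzyloxy)-3-methoxy-2-(methoxymethoxy)phenyl]-3-[4-(benzyloxy)-3-methoxyphenyl]prop-2-en-1-one F4.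
   - Weitz–Scheffer epoxidation (H2O2, NaOH, MeOH–THF) should give [4,6-bis(benzyloxy)-3-methoxy-2-(methoxymethoxy)phenyl]{trans-3-[4-(benzyloxy)-3-methoxyphenyl]oxiran-2-yl}methanone F5.
   - HCl in MeOH at 55 °C should remove the methoxymethyl group and let the freed phenol open the epoxide at the benzylic carbon with inversion, giving 12.

2. Step 12. Under alkaline peroxide the flavanonol may contract by α-ketol rearrangement to a benzofuranone, or the flavonolate formed may be cleaved oxidatively. The fallback dehydrogenates before deprotection and places the prenyl group on an acetate-protected flavonol; it sets out from 12 and returns at 16.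
   - I2 in DMSO at 110 °C should give 5,7-bis(benzyloxy)-2-[4-(benzyloxy)-3-methoxyphenyl]-3-hydroxy-8-methoxy-4H-chromen-4-one F6.
   - H2 over Pd/C should give limocitrin (3,5,7-trihydroxy-2-(4-hydroxy-3-methoxyphenyl)-8-methoxy-4H-chromen-4-one) F7.
   - Ac2O in pyridine should give limocitrin 3,5,7,4'-tetraacetate F8.
   - PhSH and imidazole in N-methylpyrrolidone at 0 °C should cleave the most labile 7-acetate to give limocitrin 3,5,4'-triacetate F9.
   - Prenyl bromide 14 with K2CO3 in acetone should give 7-O-prenyllimocitrin 3,5,4'-triacetate F10.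
   - K2CO3 in MeOH should remove the acetates to give 16.

3. Step 3. Hydrodehalogenation may outrun C–O coupling at the doubly ortho-flanked carbon, or the coupling may stall. The fallback builds the methoxy-bearing carbon by Baeyer–Villiger oxidation; it sets out from 2 and returns at 4.
   - MOMCl and NaH in DMF should give 2,4-bis(benzyloxy)-6-(methoxymethoxy)benzaldehyde F11.
   - mCPBA in CH2Cl2 should give 2,4-bis(benzyloxy)-6-(methoxymethoxy)phenyl formate F12.
   - K2CO3 in MeOH in the same flask should give 2,4-bis(benzyloxy)-6-(methoxymethoxy)phenol F13.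
   - MeI and K2CO3 in acetone should give 1,5-bis(benzyloxy)-2-methoxy-3-(methoxymethoxy)benzene F14.
   - HCl in MeOH should give 3,5-bis(benzyloxy)-2-methoxyphenol F15.
   - Ortho-formylation as in step 1 (MgCl2, Et3N, (CH2O)n) at the single free ortho carbon should give 4.

**Further compounds**

F1 | step 9 | 4,6-bis(benzyloxy)-3-methoxy-2-(methoxymethoxy)benzaldehyde | O=Cc1c(OCOC)c(OC)c(OCc2ccccc2)cc1OCc1ccccc1
F2 | step 9 | 1-[4,6-bis(benzyloxy)-3-methoxy-2-(methoxymethoxy)phenyl]ethan-1-ol (racemic) | CC(O)c1c(OCOC)c(OC)c(OCc2ccccc2)cc1OCc1ccccc1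
F3 | step 9 | 1-[4,6-bis(benzyloxy)-3-methoxy-2-(methoxymethoxy)phenyl]ethan-1-one | CC(=O)c1c(OCOC)c(OC)c(OCc2ccccc2)cc1OCc1ccccc1
F4 | step 9 | (E)-1-[4,6-bis(benzyloxy)-3-methoxy-2-(methoxymethoxy)phenyl]-3-[4-(benzyloxy)-3-methoxyphenyl]prop-2-en-1-one | COCOc1c(C(=O)/C=C/c2ccc(OCc3ccccc3)c(OC)c2)c(OCc2ccccc2)cc(OCc2ccccc2)c1OC
F5 | step 9 | [4,6-bis(benzyloxy)-3-methoxy-2-(methoxymethoxy)phenyl]{trans-3-[4-(benzyloxy)-3-methoxyphenyl]oxiran-2-yl}methanone (racemic) | COCOc1c(C(=O)[C@H]2O[C@@H]2c2ccc(OCc3ccccc3)c(OC)c2)c(OCc2ccccc2)cc(OCc2ccccc2)c1OC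
F6 | step 12 | 5,7-bis(benzyloxy)-2-[4-(benzyloxy)-3-methoxyphenyl]-3-hydroxy-8-methoxy-4H-chromen-4-one | COc1cc(-c2oc3c(OC)c(OCc4ccccc4)cc(OCc4ccccc4)c3c(=O)c2O)ccc1OCc1ccccc1
F7 | step 12 | limocitrin (3,5,7-trihydroxy-2-(4-hydroxy-3-methoxyphenyl)-8-methoxy-4H-chromen-4-one) | COc1cc(-c2oc3c(OC)c(O)cc(O)c3c(=O)c2O)ccc1O
F8 | step 12 | limocitrin 3,5,7,4'-tetraacetate | COc1cc(-c2oc3c(OC)c(OC(C)=O)cc(OC(C)=O)c3c(=O)c2OC(C)=O)ccc1OC(C)=O
F9 | step 12 | limocitrin 3,5,4'-triacetate (7-OH free) | COc1cc(-c2oc3c(OC)c(O)cc(OC(C)=O)c3c(=O)c2OC(C)=O)ccc1OC(C)=O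
F10 | step 12 | 7-O-prenyllimocitrin 3,5,4'-triacetate | COc1cc(-c2oc3c(OC)c(OCC=C(C)C)cc(OC(C)=O)c3c(=O)c2OC(C)=O)ccc1OC(C)=O
F11 | step 3 | 2,4-bis(benzyloxy)-6-(methoxymethoxy)benzaldehyde | COCOc1cc(OCc2ccccc2)cc(OCc2ccccc2)c1C=O
F12 | step 3 | 2,4-bis(benzyloxy)-6-(methoxymethoxy)phenyl formate | COCOc1cc(OCc2ccccc2)cc(OCc2ccccc2)c1OC=O
F13 | step 3 | 2,4-bis(benzyloxy)-6-(methoxymethoxy)phenol | COCOc1cc(OCc2ccccc2)cc(OCc2ccccc2)c1O
F14 | step 3 | 1,5-bis(benzyloxy)-2-methoxy-3-(methoxymethoxy)benzene | COCOc1cc(OCc2ccccc2)cc(OCc2ccccc2)c1OC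
F15 | step 3 | 3,5-bis(benzyloxy)-2-methoxyphenol | COc1c(O)cc(OCc2ccccc2)cc1OCc1ccccc1
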